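## Retrosynthetic overview

1. Numbering: oxane O1, C2 (guaiacyl-bearing), C3, C4 (OH), C5, C6; side chain C7 (carbinol), C8 (benzylic). Endgame: both O-benzyl groups come off last; the C4 carbinol comes from a C4 ketone by reduction directed by the C7 hydroxyl, and the ketone from a C4 methylidene group that serves as a temporary activating carbon.
2. Key disconnection: C2–C3 and O1–C6 in one flask. O-Benzylvanillin (C2, O1) and the cis-epoxy allylic chloride 8 (C3 to C8) are joined by an enantioselective iridium-catalyzed carbonyl allylation, and the new C2 alkoxide opens the C6–C7 epoxide in the 6-exo mode. This closes the oxane, the only ring made in the route; both arenes are bought.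
3. Enabling feature: O1 lies between the benzylic C2 (an aldehyde carbon in disguise) and C6, whose exocyclic neighbor C7 carries a free hydroxyl threo to O1. That is the imprint of a cis-epoxide opened with inversion at C6, and C3H2–C4(O) is the imprint of a 2-substituted allyl nucleophile. The 2,6-trans relation is therefore set by two independent stereospecific events and not by ring thermodynamics.
4. Fragment 8: propargyl alcohol and 3-chloro-2-(chloromethyl)propene give a Z-allylic alcohol, Sharpless epoxidation sets C6 and C7, and the primary alcohol is replaced by the aryl group through its triflate.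

Key step: step 6

Assumption: the iridium complex built on (S)-SEGPHOS is taken to give the (S)-aryl carbinol, as in the parent allylation and methallylation of aldehydes; if a test on 9 with methallyl chloride shows the opposite sense, (R)-SEGPHOS is used and nothing else changes.

## Route

Step 1
Reactants: 1 prop-2-yn-1-ol; 2 3-chloro-2-(chloromethyl)prop-1-ene (fourfold excess)
Product: 3 5-(chloromethyl)hex-5-en-2-yn-1-ol
Conditions: CuI (10 mol %), K2CO3, n-Bu4NCl, DMF, rt
Reagents that add atoms: none
Why: Copper-catalyzed coupling of a terminal alkyne with an allylic chloride through the alkynylcopper; the two allylic ends of 2 are equivalent, so SN2 and SN2' attack give the same product, and the excess of 2 should hold back a second substitution.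

Step 2
Reactants: 3 5-(chloromethyl)hex-5-en-2-yn-1-ol
Product: 4 (2Z)-5-(chloromethyl)hexa-2,5-dien-1-ol
Conditions: H2 (1 atm), Pd/CaCO3 poisoned with Pb(OAc)2, quinoline, EtOAc, rt, stopped after one equivalent
Reagents that add atoms: none
Why: Lindlar semihydrogenation delivers hydrogen syn to the alkyne and should give the Z-alkene, the poisoned surface leaving the 1,1-disubstituted alkene and the allylic C–Cl bond alone.

Step 3
Reactants: 4 (2Z)-5-(chloromethyl)hexa-2,5-dien-1-ol
Product: 5 [(2S,3R)-3-[2-(chloromethyl)prop-2-en-1-yl]oxiran-2-yl]methanol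
Conditions: Ti(Oi-Pr)4 (20 mol %), L-(+)-diethyl tartrate (24 mol %), t-BuOOH (2 equiv, decane), 4 Å molecular sieves, CH2Cl2, −20 °C
Reagents that add atoms: tert-butyl hydroperoxide, CC(C)(C)OO
Why: Sharpless asymmetric epoxidation: only the alkene of the allylic alcohol is bound and oxidized, the Z geometry gives the cis-epoxide, and L-(+)-tartrate should deliver oxygen to the face that makes the carbinol-bearing carbon S, which sets C7 (S) and C6 (R).

Step 4
Reactants: 5 [(2S,3R)-3-[2-(chloromethyl)prop-2-en-1-yl]oxiran-2-yl]methanol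
Product: 6 [(2S,3R)-3-[2-(chloromethyl)prop-2-en-1-yl]oxiran-2-yl]methyl trifluoromethanesulfonate
Conditions: Tf2O, 2,6-lutidine, CH2Cl2, −78 °C; cold filtration through silica, used at once
Reagents that add atoms: trifluoromethanesulfonic anhydride, O=S(=O)(OS(=O)(=O)C(F)(F)F)C(F)(F)F
Why: O-Sulfonylation of the primary alcohol at low temperature with a hindered base should leave the epoxide and the allylic chloride untouched; no stereocenter takes part.

Step 5
Reactants: 6 [(2S,3R)-3-[2-(chloromethyl)prop-2-en-1-yl]oxiran-2-yl]methyl trifluoromethanesulfonate; 7 [4-(benzyloxy)phenyl]magnesium bromide (1.05 equiv, commercial THF solution)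
Product: 8 (2S,3R)-2-{[4-(benzyloxy)phenyl]methyl}-3-[2-(chloromethyl)prop-2-en-1-yl]oxirane
Conditions: CuBr·SMe2 (10 mol %), Et2O/THF, −78 → −40 °C, slow addition of 7
Reagents that add atoms: none
Why: Copper-catalyzed cross-coupling of a Grignard reagent with a primary alkyl triflate, the usual way to alkylate 2,3-epoxy triflates; the triflate is by orders of magnitude the best leaving group present and should react before the allylic chloride and the epoxide, and both stereocenters are untouched.

Step 6
Reactants: 8 (2S,3R)-2-{[4-(benzyloxy)phenyl]methyl}-3-[2-(chloromethyl)prop-2-en-1-yl]oxirane; 9 4-(benzyloxy)-3-methoxybenzaldehyde (1.5 equiv)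
Product: 11 (1S)-1-[(2S,6S)-6-[4-(benzyloxy)-3-methoxyphenyl]-4-methylideneoxan-2-yl]-2-[4-(benzyloxy)phenyl]ethan-1-ol, via homoallylic epoxy alcohol 10 (not isolated)
Conditions: [Ir(cod)Cl]2 (2.5 mol %), (S)-SEGPHOS (5 mol %), 4-cyano-3-nitrobenzoic acid (10 mol %), K3PO4 (1 equiv), i-PrOH (2 equiv), THF, 60 °C; then KOt-Bu (1.5 equiv), 0 °C → rt, same flask
Reagents that add atoms: none
Why: In this transfer-hydrogenative carbonyl allylation (Krische allylation) the complex formed from [Ir(cod)Cl]2, (S)-SEGPHOS and the nitrobenzoate takes hydrogen from 2-propanol, ionizes the allylic C–Cl bond of 8 to a 2-substituted π-allyl intermediate, and its σ-allyl form adds to aldehyde 9 through a closed chair transition state (C2–C3 bond); the closest known case is the same reaction of methallyl chloride with aryl aldehydes. The chiral bisphosphine alone selects the aldehyde face and sets C2 (S), the remote epoxide having no say. The potassium alkoxide of carbinol 10 then opens the epoxide at C6 (O1–C6 bond) in a 6-exo-tet SN2 mode, the standard base-mediated cyclization of epoxy alcohols, closing the oxane through a chair in which the sp2 C4 removes one 1,3-diaxial contact. C6 is set by clean inversion of the (R)-epoxide carbon and the C7 hydroxyl is released with the configuration fixed in step 3, so the 2,6-trans relation follows from two independently set centers. The step needs (a) ionization of the allylic chloride and not of the epoxide, secured because the epoxide is separated from the alkene by C5H2 and is not allylic, (b) 6-exo rather than 7-endo opening, secured by the tether length, and (c) an intact electron-rich benzylic C2 center, secured by keeping the whole sequence basic. Material from the minor enantiomer of 8 should end as the 2,6-cis diastereomer and be removed by chromatography at this stage.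

Step 7
Reactants: 11 (1S)-1-[(2S,6S)-6-[4-(benzyloxy)-3-methoxyphenyl]-4-methylideneoxan-2-yl]-2-[4-(benzyloxy)phenyl]ethan-1-ol
Product: 13 (2S,6S)-2-[4-(benzyloxy)-3-methoxyphenyl]-6-[(1S)-2-[4-(benzyloxy)phenyl]-1-hydroxyethyl]oxan-4-one, via spiro ozonide 12 (not isolated)
Conditions: O3, CH2Cl2, −78 °C, Sudan Red 7B as end-point indicator; then PPh3, −78 °C → rt
Reagents that add atoms: ozone, [O-][O+]=O
Why: Ozonolysis with reductive work-up (Criegee mechanism): the 1,1-disubstituted alkene should react far faster than the alkoxyarenes, and the neutral work-up avoids retro-oxa-Michael epimerization at C2 and C6.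

Step 8
Reactants: 13 (2S,6S)-2-[4-(benzyloxy)-3-methoxyphenyl]-6-[(1S)-2-[4-(benzyloxy)phenyl]-1-hydroxyethyl]oxan-4-one
Product: 14 (2S,4S,6S)-2-[4-(benzyloxy)-3-methoxyphenyl]-6-[(1S)-2-[4-(benzyloxy)phenyl]-1-hydroxyethyl]oxan-4-ol
Conditions: Me4NBH(OAc)3 (5 equiv), MeCN/AcOH (1:1), −30 → 0 °C
Reagents that add atoms: none
Why: Hydroxyl-directed reduction (Saksena–Evans reduction): the C7 hydroxyl exchanges onto boron and the hydride should be delivered within the complex to the C4 face that carries the axial C6 side chain, which places the new hydroxyl equatorial and cis to the C2 aryl group (4S), also the more stable epimer.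

Step 9
Reactants: 14 (2S,4S,6S)-2-[4-(benzyloxy)-3-methoxyphenyl]-6-[(1S)-2-[4-(benzyloxy)phenyl]-1-hydroxyethyl]oxan-4-ol
Product: 15 (2S,4S,6S)-2-(4-hydroxy-3-methoxyphenyl)-6-[(1S)-1-hydroxy-2-(4-hydroxyphenyl)ethyl]oxan-4-ol
Conditions: H2 (1 atm), 10% Pd/C, EtOAc/EtOH, rt, stopped at two equivalents
Reagents that add atoms: none
Why: Hydrogenolysis of the two aryl benzyl ethers, which should cleave much faster than the cyclic benzylic C2–O1 bond under neutral conditions; no stereocenter is touched.

## Compound list

1 | prop-2-yn-1-ol | OCC#C | starting material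
2 | 3-chloro-2-(chloromethyl)prop-1-ene | ClCC(=C)CCl | starting material
3 | 5-(chloromethyl)hex-5-en-2-yn-1-ol | OCC#CCC(=C)CCl | intermediate
4 | (2Z)-5-(chloromethyl)hexa-2,5-dien-1-ol | OC/C=C\CC(=C)CCl | intermediate
5 | [(2S,3R)-3-[2-(chloromethyl)prop-2-en-1-yl]oxiran-2-yl]methanol | ClCC(=C)C[C@H]1O[C@H]1CO | intermediate
6 | [(2S,3R)-3-[2-(chloromethyl)prop-2-en-1-yl]oxiran-2-yl]methyl trifluoromethanesulfonate | ClCC(=C)C[C@H]1O[C@H]1COS(=O)(=O)C(F)(F)F | intermediate
7 | [4-(benzyloxy)phenyl]magnesium bromide | Br[Mg]c1ccc(OCc2ccccc2)cc1 | starting material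
8 | (2S,3R)-2-{[4-(benzyloxy)phenyl]methyl}-3-[2-(chloromethyl)prop-2-en-1-yl]oxirane | ClCC(=C)C[C@H]1O[C@H]1Cc1ccc(OCc2ccccc2)cc1 | intermediate
9 | 4-(benzyloxy)-3-methoxybenzaldehyde | COc1cc(C=O)ccc1OCc1ccccc1 | starting material
10 | (1S)-1-[4-(benzyloxy)-3-methoxyphenyl]-3-{[(2R,3S)-3-{[4-(benzyloxy)phenyl]methyl}oxiran-2-yl]methyl}but-3-en-1-ol | COc1cc([C@@H](O)CC(=C)C[C@H]2O[C@H]2Cc2ccc(OCc3ccccc3)cc2)ccc1OCc1ccccc1 | intermediate
11 | (1S)-1-[(2S,6S)-6-[4-(benzyloxy)-3-methoxyphenyl]-4-methylideneoxan-2-yl]-2-[4-(benzyloxy)phenyl]ethan-1-ol | COc1cc([C@@H]2CC(=C)C[C@@H]([C@@H](O)Cc3ccc(OCc4ccccc4)cc3)O2)ccc1OCc1ccccc1 | intermediate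
12 | secondary ozonide of 11: the oxane of 11 with C4 as the spiro carbon of a 1,2,4-trioxolane in place of the methylidene group, both epimers at the spiro carbon | COc1cc([C@@H]2CC3(OOCO3)C[C@@H]([C@@H](O)Cc4ccc(OCc5ccccc5)cc4)O2)ccc1OCc1ccccc1 | intermediate
13 | (2S,6S)-2-[4-(benzyloxy)-3-methoxyphenyl]-6-[(1S)-2-[4-(benzyloxy)phenyl]-1-hydroxyethyl]oxan-4-one | COc1cc([C@@H]2CC(=O)C[C@@H]([C@@H](O)Cc3ccc(OCc4ccccc4)cc3)O2)ccc1OCc1ccccc1 | intermediate
14 | (2S,4S,6S)-2-[4-(benzyloxy)-3-methoxyphenyl]-6-[(1S)-2-[4-(benzyloxy)phenyl]-1-hydroxyethyl]oxan-4-ol | COc1cc([C@@H]2C[C@H](O)C[C@@H]([C@@H](O)Cc3ccc(OCc4ccccc4)cc3)O2)ccc1OCc1ccccc1 | intermediate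
15 | (2S,4S,6S)-2-(4-hydroxy-3-methoxyphenyl)-6-[(1S)-1-hydroxy-2-(4-hydroxyphenyl)ethyl]oxan-4-ol | COc1cc([C@@H]2C[C@H](O)C[C@@H]([C@@H](O)Cc3ccc(O)cc3)O2)ccc1O | target

## Step count and risks

Total step count: 9. Longest linear sequence: 9 steps (1 to 15); 2, 7 and 9 are purchased.

Steps most likely to fail:

Step 6. The π-allyl iridium intermediate from the bulky 2-substituted chloride may be reduced to the methyl compound faster than it adds to the aldehyde, or may add with poor face selection. The fallback replaces the iridium chemistry by a chiral-acid-catalyzed allylboration. It sets out from 8, which is borylated with bis(pinacolato)diboron and Pd2(dba)3 in THF (Miyaura-type allylic borylation) to the pinacol allylboronate F1. F1 and aldehyde 9 are joined with (S)-3,3'-bis(2,4,6-triisopropylphenyl)-1,1'-binaphthyl-2,2'-diyl hydrogen phosphate (5 mol %) in toluene at −30 °C, where the acid organizes a closed chair transition state and should give carbinol 10, now isolated. Treatment of 10 with KOt-Bu in THF closes the oxane, and the fallback comes back to the route at 11.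

Step 5. The arylcopper species may attack the allylic chloride or the epoxide in competition with the triflate. The fallback introduces the aryl group after ring formation, when no allylic chloride is left. It sets out from 5, which is silylated (t-BuMe2SiCl, imidazole, DMF) to the silyl ether F2. F2 and 9 are taken through the conditions of step 6; the uncyclized carbinol F3 is not isolated and closes to the silyloxy oxane F4, where a shift of the silyl group to the neighboring oxygen would be harmless. Fluoride (n-Bu4NF, THF) gives the diol F5. Selective sulfonylation of the primary hydroxyl (TsCl, Et3N, catalytic Bu2SnO) gives the monotosylate F6, which K2CO3 in MeOH closes to the terminal epoxide F7 with C7 retained. Copper-catalyzed opening of F7 at its CH2 terminus with Grignard reagent 7 (CuI 10 mol %, THF, −30 °C) gives 11, where the fallback comes back to the route.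

Step 8. The hydride may not be delivered through the boron-bound C7 oxygen, and external attack from the equatorial direction would then give the axial (4R) carbinol. The fallback gives up kinetic delivery for thermodynamic control. It sets out from 13, which is reduced by electron transfer with SmI2 in THF/i-PrOH at rt; this mode of reduction favors the more stable equatorial carbinol, and the fallback comes back to the route at 14 without a new compound.

## Further compounds

F1 | step 6 | 2-{2-[((2R,3S)-3-{[4-(benzyloxy)phenyl]methyl}oxiran-2-yl)methyl]prop-2-en-1-yl}-4,4,5,5-tetramethyl-1,3,2-dioxaborolane | CC1(C)OB(CC(=C)C[C@H]2O[C@H]2Cc2ccc(OCc3ccccc3)cc2)OC1(C)C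
F2 | step 5 | tert-butyl{[(2S,3R)-3-[2-(chloromethyl)prop-2-en-1-yl]oxiran-2-yl]methoxy}dimethylsilane | ClCC(=C)C[C@H]1O[C@H]1CO[Si](C)(C)C(C)(C)C
F3 | step 5 | (1S)-1-[4-(benzyloxy)-3-methoxyphenyl]-3-{[(2R,3S)-3-({[tert-butyl(dimethyl)silyl]oxy}methyl)oxiran-2-yl]methyl}but-3-en-1-ol | COc1cc([C@@H](O)CC(=C)C[C@H]2O[C@H]2CO[Si](C)(C)C(C)(C)C)ccc1OCc1ccccc1
F4 | step 5 | (1S)-1-[(2S,6S)-6-[4-(benzyloxy)-3-methoxyphenyl]-4-methylideneoxan-2-yl]-2-{[tert-butyl(dimethyl)silyl]oxy}ethan-1-ol | COc1cc([C@@H]2CC(=C)C[C@@H]([C@@H](O)CO[Si](C)(C)C(C)(C)C)O2)ccc1OCc1ccccc1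
F5 | step 5 | (1S)-1-[(2S,6S)-6-[4-(benzyloxy)-3-methoxyphenyl]-4-methylideneoxan-2-yl]ethane-1,2-diol | COc1cc([C@@H]2CC(=C)C[C@@H]([C@@H](O)CO)O2)ccc1OCc1ccccc1
F6 | step 5 | (2S)-2-[(2S,6S)-6-[4-(benzyloxy)-3-methoxyphenyl]-4-methylideneoxan-2-yl]-2-hydroxyethyl 4-methylbenzenesulfonate | COc1cc([C@@H]2CC(=C)C[C@@H]([C@@H](O)COS(=O)(=O)c3ccc(C)cc3)O2)ccc1OCc1ccccc1
F7 | step 5 | (2S,6S)-2-[4-(benzyloxy)-3-methoxyphenyl]-4-methylidene-6-[(2S)-oxiran-2-yl]oxane | COc1cc([C@@H]2CC(=C)C[C@@H]([C@@H]3CO3)O2)ccc1OCc1ccccc1
F0 | step 8 | none | none
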